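**Retrosynthetic overview**

1. The route rests on the pyranone ring of the coumarin (O1, C2, C3, C4, fused across C4a–C8a). It is closed last from salicylaldehyde 13 and Ph3P=C=C=O, forming O1–C2 and C3=C4; ring carbons C1 and C2 of the benzaldehyde become C4a and C8a. The C5' hydroxyl is unmasked afterwards.
2. Aldehyde 13 is cut at the C7–O–C1' ether. Mitsunobu coupling joins epoxy alcohol 9 to the unchelated 4-OH of 2,4-dihydroxy-3-methoxybenzaldehyde 12 (formylation of 2-methoxyresorcinol). The 2-OH, hydrogen-bonded to the aldehyde, stays free for the annulation.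
3. Epoxy alcohol 9 comes from Sharpless epoxidation (C2', C3') of E-allylic alcohol 8. Alcohol 8 comes from zirconium-catalysed methylalumination and hydroxymethylation of alkyne 5, and C5' is set by asymmetric propargylboration of prenal.
4. Ring order: benzene ring bought; oxirane in step 4; pyranone ring in step 7.

Key step: step 7

Locants: coumarin O1 to C8a; side chain C1' (OCH2) to C8'.

Assumption: (R)-TRIP (3,3'-bis(2,4,6-triisopropylphenyl)-1,1'-binaphthyl-2,2'-diyl hydrogen phosphate) is taken to direct the allenylboronate to the Re face of the enal, as it does with aryl aldehydes; the (S)-acid would be used if the sense proved opposite.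

**Route**

Step 1
Reactants: 1 3-methylbut-2-enal (prenal); 2 allenylboronic acid pinacol ester
Product: 4 (4R)-2-methylhept-2-en-6-yn-4-ol, via pinacol borate ester 3 (not isolated)
Conditions: (R)-TRIP (10 mol%), 4 Å MS, toluene, 0 °C; then aq. NaHCO3
Reagents that add atoms: none
Why: Chiral phosphoric acid catalysed propargylboration, in which the allenylboronate reacts through a closed six-membered SE2' transition state held by the acid, so that only the homopropargylic regioisomer forms and attack on the Re face of the aldehyde should set C5' as R.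

Step 2
Reactants: 4 (4R)-2-methylhept-2-en-6-yn-4-ol
Product: 5 triethyl{[(4R)-2-methylhept-2-en-6-yn-4-yl]oxy}silane
Conditions: Et3SiCl, imidazole, CH2Cl2, 0 °C
Reagents that add atoms: chlorotriethylsilane, CC[Si](Cl)(CC)CC
Why: Standard silylation of a secondary alcohol, which protects C5'–OH from the organometallic steps and ensures that later only the primary allylic hydroxyl can direct an epoxidation.

Step 3
Reactants: 5 triethyl{[(4R)-2-methylhept-2-en-6-yn-4-yl]oxy}silane
Product: 8 (2E,5R)-3,7-dimethyl-5-(triethylsilyloxy)octa-2,6-dien-1-ol, via alkenyldimethylalane 6 (not isolated), via lithium alkenylaluminate 7 (not isolated)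
Conditions: AlMe3, Cp2ZrCl2 (25 mol%), CH2Cl2, 0 °C to rt; evaporate, hexane; n-BuLi, −78 to 0 °C; (CH2O)n, THF, rt; aq. KNaC4H4O6 (potassium sodium tartrate)
Reagents that add atoms: trimethylaluminium, C[Al](C)C; paraformaldehyde (as formaldehyde), C=O
Why: Negishi zirconium-catalysed carboalumination adds methyl and aluminium syn across the terminal alkyne (methyl to the internal carbon), and hydroxymethylation of the derived ate complex proceeds with retention, which fixes the E geometry of C2'=C3'.

Step 4
Reactants: 8 (2E,5R)-3,7-dimethyl-5-(triethylsilyloxy)octa-2,6-dien-1-ol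
Product: 9 {(2R,3R)-3-methyl-3-[(2R)-4-methyl-2-(triethylsilyloxy)pent-3-en-1-yl]oxiran-2-yl}methanol
Conditions: Ti(OiPr)4 (10 mol%), D-(−)-diethyl tartrate (12 mol%), t-BuOOH, 4 Å MS, CH2Cl2, −20 °C
Reagents that add atoms: tert-butyl hydroperoxide, CC(C)(C)OO
Why: Sharpless asymmetric epoxidation, in which D-(−)-tartrate should deliver oxygen to the face of the E-allylic alcohol that gives the (2R,3R)-epoxide (as with geraniol) under reagent control, while the C6'=C7' alkene is untouched because its allylic oxygen is silylated.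

Step 5
Reactants: 10 2-methoxyresorcinol
Product: 12 2,4-dihydroxy-3-methoxybenzaldehyde, via aryl iminium chloride 11 (not isolated)
Conditions: POCl3, DMF, MeCN, −15 °C to rt; then H2O, 50 °C
Reagents that add atoms: N,N-dimethylformamide, CN(C)C=O; water, O
Why: Vilsmeier–Haack formylation at the position ortho to one hydroxyl and para to the other (the two such positions are equivalent), and the iminium group deactivates the ring against a second formylation.

Step 6
Reactants: 9 epoxy alcohol; 12 2,4-dihydroxy-3-methoxybenzaldehyde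
Product: 13 2-hydroxy-3-methoxy-4-({(2R,3R)-3-methyl-3-[(2R)-4-methyl-2-(triethylsilyloxy)pent-3-en-1-yl]oxiran-2-yl}methoxy)benzaldehyde
Conditions: PPh3, DIAD, THF, 0 °C to rt
Reagents that add atoms: none
Why: Mitsunobu etherification by displacement at the primary C1' (no stereocentre is touched), in which the more acidic, unchelated 4-OH reacts while the 2-OH stays locked in its hydrogen bond to the aldehyde.

Step 7
Reactants: 13 salicylaldehyde ether; 14 ketenylidenetriphenylphosphorane
Product: 16 8-methoxy-7-({(2R,3R)-3-methyl-3-[(2R)-4-methyl-2-(triethylsilyloxy)pent-3-en-1-yl]oxiran-2-yl}methoxy)-2H-chromen-2-one, via aryl phosphoranylideneacetate 15 (not isolated)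
Conditions: Ph3P=C=C=O (1.3 equiv), toluene, 110 °C
Reagents that add atoms: none
Why: The phenolic O–H of 13, the only O–H in the molecule, adds across the cumulated C=C of the ylide to give the ester-stabilised ylide 15 (O1–C2), whose ylide carbon then attacks the ortho formyl group; the oxaphosphetane collapses to C3=C4 and Ph3PO. The closest known reaction type is the addition/intramolecular Wittig annulation of 2-hydroxybenzaldehydes with ketenylidenetriphenylphosphorane, an established coumarin synthesis. The pyranone ring closes in a 6-exo-trig mode at the ylide carbon, and a six-membered ring can hold only the cis C3=C4 alkene. No stereocentre is formed; C2', C3' and C5' are remote from the reacting atoms and see only a neutral, aprotic medium, so the epoxide, the silyl ether and the isobutenyl group should pass unchanged. The step needs chemoselectivity for a single acylation site and control of ring size, and the substrate secures both: C5'–OH is silylated, the C7 oxygen is etherified, and the free hydroxyl sits ortho to the aldehyde.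

Step 8
Reactants: 16 coumarin triethylsilyl ether
Product: 17 7-({(2R,3R)-3-[(2R)-2-hydroxy-4-methylpent-3-en-1-yl]-3-methyloxiran-2-yl}methoxy)-8-methoxy-2H-chromen-2-one
Conditions: Bu4NF, AcOH (1:1), THF, 0 °C to rt
Reagents that add atoms: none
Why: Fluoride-induced cleavage of a secondary triethylsilyl ether, buffered with acetic acid so that the lactone, the trisubstituted epoxide and the allylic alcohol should survive.

**Compound list**

1 | 3-methylbut-2-enal (prenal) | CC(C)=CC=O | starting material
2 | 4,4,5,5-tetramethyl-2-(propa-1,2-dien-1-yl)-1,3,2-dioxaborolane (allenylboronic acid pinacol ester) | C=C=CB1OC(C)(C)C(C)(C)O1 | starting material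
3 | 4,4,5,5-tetramethyl-2-{[(4R)-2-methylhept-2-en-6-yn-4-yl]oxy}-1,3,2-dioxaborolane | C#CC[C@@H](OB1OC(C)(C)C(C)(C)O1)C=C(C)C | intermediate
4 | (4R)-2-methylhept-2-en-6-yn-4-ol | C#CC[C@@H](O)C=C(C)C | intermediate
5 | triethyl{[(4R)-2-methylhept-2-en-6-yn-4-yl]oxy}silane | C#CC[C@@H](O[Si](CC)(CC)CC)C=C(C)C | intermediate
6 | [(1E,4R)-2,6-dimethyl-4-(triethylsilyloxy)hepta-1,5-dien-1-yl]dimethylalumane | C[Al](C)/C=C(\C)C[C@@H](O[Si](CC)(CC)CC)C=C(C)C | intermediate
7 | lithium butyl[(1E,4R)-2,6-dimethyl-4-(triethylsilyloxy)hepta-1,5-dien-1-yl]dimethylaluminate | [Li+].CCCC[Al-](C)(C)/C=C(\C)C[C@@H](O[Si](CC)(CC)CC)C=C(C)C | intermediate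
8 | (2E,5R)-3,7-dimethyl-5-(triethylsilyloxy)octa-2,6-dien-1-ol | OC/C=C(\C)C[C@@H](O[Si](CC)(CC)CC)C=C(C)C | intermediate
9 | {(2R,3R)-3-methyl-3-[(2R)-4-methyl-2-(triethylsilyloxy)pent-3-en-1-yl]oxiran-2-yl}methanol | OC[C@H]1O[C@]1(C)C[C@@H](O[Si](CC)(CC)CC)C=C(C)C | intermediate
10 | 2-methoxybenzene-1,3-diol (2-methoxyresorcinol) | COc1c(O)cccc1O | starting material
11 | N-[(2,4-dihydroxy-3-methoxyphenyl)methylidene]-N-methylmethanaminium chloride | C[N+](C)=Cc1ccc(O)c(OC)c1O.[Cl-] | intermediate
12 | 2,4-dihydroxy-3-methoxybenzaldehyde | O=Cc1ccc(O)c(OC)c1O | intermediate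
13 | 2-hydroxy-3-methoxy-4-({(2R,3R)-3-methyl-3-[(2R)-4-methyl-2-(triethylsilyloxy)pent-3-en-1-yl]oxiran-2-yl}methoxy)benzaldehyde | O=Cc1ccc(OC[C@H]2O[C@]2(C)C[C@@H](O[Si](CC)(CC)CC)C=C(C)C)c(OC)c1O | intermediate
14 | ketenylidenetriphenylphosphorane | O=C=C=P(c1ccccc1)(c1ccccc1)c1ccccc1 | starting material
15 | 6-formyl-2-methoxy-3-({(2R,3R)-3-methyl-3-[(2R)-4-methyl-2-(triethylsilyloxy)pent-3-en-1-yl]oxiran-2-yl}methoxy)phenyl (triphenyl-λ5-phosphanylidene)acetate | O=Cc1ccc(OC[C@H]2O[C@]2(C)C[C@@H](O[Si](CC)(CC)CC)C=C(C)C)c(OC)c1OC(=O)C=P(c1ccccc1)(c1ccccc1)c1ccccc1 | intermediate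
16 | 8-methoxy-7-({(2R,3R)-3-methyl-3-[(2R)-4-methyl-2-(triethylsilyloxy)pent-3-en-1-yl]oxiran-2-yl}methoxy)-2H-chromen-2-one | COc1c(OC[C@H]2O[C@]2(C)C[C@@H](O[Si](CC)(CC)CC)C=C(C)C)ccc2ccc(=O)oc12 | intermediate
17 | 7-({(2R,3R)-3-[(2R)-2-hydroxy-4-methylpent-3-en-1-yl]-3-methyloxiran-2-yl}methoxy)-8-methoxy-2H-chromen-2-one | COc1c(OC[C@H]2O[C@]2(C)C[C@@H](O)C=C(C)C)ccc2ccc(=O)oc12 | target

**Step count**

Total: 8 steps. Longest linear sequence: 7 steps (steps 1, 2, 3, 4, 6, 7, 8).

**Steps most likely to fail, with fallbacks**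

Step 7. The addition of the hindered, hydrogen-bonded phenol to the cumulated ylide may be slow, so that the ylide is lost to moisture or self-condensation, or the ester ylide olefinates a second molecule of aldehyde instead of its own. The fallback sets out from 13 and comes back at 16, and forms O1–C2 by acylation instead of ketene addition. Phenol 13 is acylated with bromoacetyl bromide and 2,6-lutidine (CH2Cl2, −20 °C) to the aryl bromoacetate F1. PPh3 (MeCN, rt) converts it to the phosphonium bromide F2. Et3N (CH2Cl2, rt) then deprotonates F2 to ylide 15, which closes to 16 by the same intramolecular Wittig reaction at room temperature.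

Step 3. The Lewis-acidic carboalumination medium may ionise or desilylate the allylic silyl ether at C5', and capture of the ate complex by formaldehyde may be incomplete. The fallback sets out from 5 and comes back at 8, and avoids Lewis acids. Alkyne 5 is deprotonated with n-BuLi (THF, −78 °C) and hydroxymethylated with (CH2O)n to the propargylic alcohol (5R)-7-methyl-5-(triethylsilyloxy)oct-6-en-2-yn-1-ol F3. Trans-hydroalumination with NaAlH2(OCH2CH2OMe)2 (THF, 0 °C) followed by iodinolysis (I2, −78 °C) should give the (2Z)-3-iodo allylic alcohol F4. Me2CuLi (Et2O, 0 °C) replaces iodine by methyl with retention and returns 8.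

Step 1. Facial discrimination on the β,β-disubstituted enal may be poor, or turnover slow. The fallback sets out from 1 and comes back at 4, and replaces catalytic asymmetric C–C bond formation by resolution. Barbier propargylation of 1 (Zn, propargyl bromide, THF/aq. NH4Cl) gives the racemic alcohol 2-methylhept-2-en-6-yn-4-ol F5. Sharpless kinetic resolution (Ti(OiPr)4, L-(+)-diisopropyl tartrate, t-BuOOH 0.6 equiv, 4 Å MS, CH2Cl2, −20 °C) should consume the (S)-enantiomer as the epoxy alcohol (1S)-1-[(2S)-3,3-dimethyloxiran-2-yl]but-3-yn-1-ol F6. The unreacted (R)-alcohol 4 is separated by chromatography; the cis-methyl group on the alkene is expected to lower the selectivity, so the resolution is run past half conversion.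

**Further compounds**

F1 | step 7 | 6-formyl-2-methoxy-3-({(2R,3R)-3-methyl-3-[(2R)-4-methyl-2-(triethylsilyloxy)pent-3-en-1-yl]oxiran-2-yl}methoxy)phenyl bromoacetate | O=Cc1ccc(OC[C@H]2O[C@]2(C)C[C@@H](O[Si](CC)(CC)CC)C=C(C)C)c(OC)c1OC(=O)CBr
F2 | step 7 | {2-[6-formyl-2-methoxy-3-({(2R,3R)-3-methyl-3-[(2R)-4-methyl-2-(triethylsilyloxy)pent-3-en-1-yl]oxiran-2-yl}methoxy)phenoxy]-2-oxoethyl}triphenylphosphonium bromide | O=Cc1ccc(OC[C@H]2O[C@]2(C)C[C@@H](O[Si](CC)(CC)CC)C=C(C)C)c(OC)c1OC(=O)C[P+](c1ccccc1)(c1ccccc1)c1ccccc1.[Br-]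
F3 | step 3 | (5R)-7-methyl-5-(triethylsilyloxy)oct-6-en-2-yn-1-ol | OCC#CC[C@@H](O[Si](CC)(CC)CC)C=C(C)C
F4 | step 3 | (2Z,5R)-3-iodo-7-methyl-5-(triethylsilyloxy)octa-2,6-dien-1-ol | OC/C=C(\I)C[C@@H](O[Si](CC)(CC)CC)C=C(C)C
F5 | step 1 | racemic 2-methylhept-2-en-6-yn-4-ol | C#CCC(O)C=C(C)C
F6 | step 1 | (1S)-1-[(2S)-3,3-dimethyloxiran-2-yl]but-3-yn-1-ol | C#CC[C@H](O)[C@@H]1OC1(C)C
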